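Turn the percentages into molarity first.

| flask | Z | remark | time |
|---|---|---|---|
| spring | 1 M | run made earlier |  |
| midnight | 2.2 M | run made earlier |  |
| flask | 1.5 M |  | 5.0 h |

| run | time / h | E / % | Q / % | Z / % |
|---|---|---|---|---|
| spring | 1.00 | 24.0 | 6.5 | 70.6 |
| spring | 2.00 | 42.4 | 14.0 | 42.9 |
| spring | 3.00 | 55.7 | 23.3 | 18.7 |
| spring | 4.00 | 65.2 | 31.6 | 0.1 |
| midnight | 0.333 | 3.0 | 1.0 | 95.3 |
| midnight | 0.667 | 7.4 | 1.7 | 90.2 |
| midnight | 1.50 | 15.9 | 4.1 | 79.9 |
| midnight | 4.00 | 30.0 | 14.3 | 54.1 |

(readings scatter by 0.3 percentage points)

- the E standing at 5.0 h, as a percentage of the Z charged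
- concentration of Q in solution at 5.0 h, in percent of saturation

At 4.00 h the spring run holds 0.652 M of E and the midnight run 0.660 M, though their charges of Z differ. Solid lost by then also matches: 0.999 M in spring, 1.01 M at midnight. So my working rule is that, while solid remains in these runs, E in molar terms follows one curve, and a spring percentage converts to this flask by the charge ratio 0.667, spring's charge over the flask's.

Now turn the question round: the rule's condition fails here if this flask's solid is gone before 5.0 h. Taking the loss read at midnight, I reckon this flask to hold about 0.490 M of Z at 4.00 h. For the opposite outcome it has to lose that within the remaining time, but the midnight run lost Z at 0.227 M h⁻¹ on average between 1.50 h and 4.00 h, which is less than that needs.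

So I keep the rule and extend the spring curve past its last reading, where spring's own solid reads 0.1%; the extension stands for a flask with solid left, not for the spring run. The last two hourly gains of E in spring read as the ratio 0.714, and one more gain at that ratio, times the charge ratio, gives my estimate of 48.0%. The forecast, holding that “E doesn't depend on the Z charge”, says 48.2% (46.5% to 50%), slightly above mine, and 47% (39% to 56%) of saturation.

The flask gives 48.3% and 46.7%.

    Q ⇌ E + X (K = 1.37 M, k = 0.00405 s⁻¹)
    2 Q → D (k = 4.59 × 10⁻⁵ M⁻¹ s⁻¹)
    Z ⇌ Q, rate k3*(cs3 - [Q]) while solid is left; crystals form when [Q] > cs3 (solubility = 0.830 M, k = 1.04 × 10⁻⁴ s⁻¹)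

This flask still has 20.2% of Z as solid at 5.00 h. Divided by 0.667, its E reads 72.4% of spring's charge, where my extended spring curve read 72.0%. Now read the same flask at 2.0 h: the charge ratio on spring's 42.4% gives 28.3%. That neighbouring flask stands at 28.4%.

The earlier runs and the new flask come from a simulation from invented constants, noise included.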